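**Retrosynthetic overview**
The butenolide is attached last, preformed, by a C12–C13 Negishi coupling of a C12 alkylzinc with 3-bromofuran-2(5H)-one.
Ring A is disconnected at C1–C10 and C2–C3 into three pieces: an exocyclic C10=C20 methylene on ring B, a 2-methylmalondialdehyde unit on C5 (C3, C4, C18, C19), and acrolein (C1, C2, plus a formyl group on C2 that is later lost as CO).
The enabling feature lies in ring A: the methyl-bearing quaternary C10 and the carbinol C3 are 1,4-related through C4–C5, and C4 carries two oxygenated one-carbon arms (C3 inside ring A, C19 outside). The C10 methyl can therefore be born from a methylene by hydrogen-atom transfer, and a symmetric dialdehyde can serve at C4, with the ring closure itself choosing the arm and fixing quaternary C4.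
Ring B comes from (S)-cyclohex-3-ene-1-carboxylic acid (C8 and C17); iodolactonisation moves oxygen to C10, and C9 and C5 are then set by enolate alkylation and radical malonylation under thermodynamic control.
Order of rings: ring B (chiral pool), ring A (key annulation), butenolide ring (coupled on intact).

Key step: step 13

Remark: carbons are named by labdane numbering (ring A = C1–C5 and C10; ring B = C5–C10; C17 on C8; C18 and C19 on C4; C20 on C10; side chain C11–C16); TBS = tert-butyldimethylsilyl; the five starting materials are taken to be commercial.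

Step 1
Reactants: 1 (S)-cyclohex-3-ene-1-carboxylic acid
Product: 2 (1S,4S,5S)-4-iodo-6-oxabicyclo[3.2.1]octan-7-one
Conditions: I2, KI, NaHCO3, H2O, rt, dark
Reagents that add atoms: iodine, II
Why: Iodolactonisation, in which the carboxylate opens the iodonium ion anti at the nearer alkene carbon to give the bridged γ-lactone, so the new C10–O bond is forced cis to C17 and the iodide on C5 is trans to it.

Step 2
Reactants: 2 (1S,4S,5S)-4-iodo-6-oxabicyclo[3.2.1]octan-7-one
Product: 3 (1S,5S)-6-oxabicyclo[3.2.1]oct-3-en-7-one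
Conditions: DBU, toluene, 80 °C
Reagents that add atoms: none
Why: E2 dehydroiodination of the axial iodide with the anti-periplanar hydrogen on C6 moves the unsaturation to C5=C6 and leaves an allylic lactone, with no stereocentre touched.

Step 3
Reactants: 3 (1S,5S)-6-oxabicyclo[3.2.1]oct-3-en-7-one
Product: 4 (1S,5S)-5-(hydroxymethyl)cyclohex-2-en-1-ol
Conditions: LiAlH4, THF, 0 °C
Reagents that add atoms: none
Why: Hydride reduction of the lactone gives the cis allylic alcohol and primary alcohol pair, both stereocentres being carried over unchanged.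

Step 4
Reactants: 4 (1S,5S)-5-(hydroxymethyl)cyclohex-2-en-1-ol
Product: 5 (1S,5S)-5-(TBSOCH2)cyclohex-2-en-1-ol
Conditions: TBSCl, imidazole, CH2Cl2, −20 °C
Reagents that add atoms: tert-butyldimethylsilyl chloride, CC(C)(C)[Si](C)(C)Cl
Why: Selective silylation of the unhindered primary hydroxyl (C17) over the secondary allylic one.

Step 5
Reactants: 5 (1S,5S)-5-(TBSOCH2)cyclohex-2-en-1-ol
Product: 6 (S)-5-(TBSOCH2)cyclohex-2-en-1-one
Conditions: MnO2, CH2Cl2, rt
Reagents that add atoms: none
Why: Allylic alcohol oxidation with MnO2 gives the cyclohexenone (C10 ketone, C5=C6), leaving C8 as the only stereocentre.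

Step 6
Reactants: 7 2-(benzyloxy)ethanol
Product: 8 2-(benzyloxy)ethyl trifluoromethanesulfonate
Conditions: Tf2O, pyridine, CH2Cl2, −40 °C; used directly
Reagents that add atoms: trifluoromethanesulfonic anhydride, O=S(=O)(OS(=O)(=O)C(F)(F)F)C(F)(F)F
Why: Triflation of a primary alcohol gives a two-carbon electrophile reactive enough for C-alkylation of a ketone enolate.

Step 7
Reactants: 6 (S)-5-(TBSOCH2)cyclohex-2-en-1-one; 8 2-(benzyloxy)ethyl trifluoromethanesulfonate
Product: 10 (5S,6R)-6-[2-(benzyloxy)ethyl]-5-(TBSOCH2)cyclohex-2-en-1-one, via lithium dienolate 9 (not isolated)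
Conditions: LiN(iPr)2, THF, −78 °C; then 8, −78 to −30 °C
Reagents that add atoms: none
Why: Kinetic α′-deprotonation of the enone and enolate alkylation by the primary triflate, the electrophile entering anti to the adjacent C8 substituent so that C9 is set trans to C8 (also the thermodynamic arrangement).

Step 8
Reactants: 10 (5S,6R)-6-[2-(benzyloxy)ethyl]-5-(TBSOCH2)cyclohex-2-en-1-one
Product: 11 {(1S,2R)-2-[2-(benzyloxy)ethyl]-3-(triethylsilyloxy)cyclohex-3-en-1-yl}methyl TBS ether
Conditions: Et3SiH, RhCl(PPh3)3 (1 mol %), toluene, 50 °C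
Reagents that add atoms: triethylsilane, CC[SiH](CC)CC
Why: Rh-catalysed 1,4-hydrosilylation of the enone with a monohydrosilane gives the silyl enol ether regiospecifically toward C5 without touching C9.

Step 9
Reactants: 11 {(1S,2R)-2-[2-(benzyloxy)ethyl]-3-(triethylsilyloxy)cyclohex-3-en-1-yl}methyl TBS ether; 12 diethyl 2-bromo-2-methylpropanedioate
Product: 14 diethyl 2-[(1R,3R,4S)-3-[2-(benzyloxy)ethyl]-2-oxo-4-(TBSOCH2)cyclohexyl]-2-methylpropanedioate, via C5-epimer mixture 13 (not isolated)
Conditions: Ir(ppy)3 (1 mol %), MeCN, blue LEDs, rt; then DBU (0.2 equiv), CH2Cl2, rt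
Reagents that add atoms: none
Why: Photoredox radical alkylation of a silyl enol ether by an α-bromomalonate (the electrophilic tertiary malonyl radical adds at C5, then oxidation and loss of the silyl group give the ketone), followed by base equilibration that places C5 equatorial, the all-equatorial 2,6-cis-2,3-trans ketone being the thermodynamic isomer anchored by the fixed C8 centre.

Step 10
Reactants: 14 diethyl 2-[(1R,3R,4S)-3-[2-(benzyloxy)ethyl]-2-oxo-4-(TBSOCH2)cyclohexyl]-2-methylpropanedioate
Product: 15 diethyl 2-[(1S,3R,4S)-3-[2-(benzyloxy)ethyl]-2-methylidene-4-(TBSOCH2)cyclohexyl]-2-methylpropanedioate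
Conditions: Zn, CH2Br2, TiCl4, THF/CH2Cl2, 0 °C to rt
Reagents that add atoms: dibromomethane, BrCBr
Why: Takai–Lombardo methylenation, a non-basic titanium methylene reagent that should olefinate the hindered, epimerisable ketone without touching the esters or the α-stereocentres.

Step 11
Reactants: 15 diethyl 2-[(1S,3R,4S)-3-[2-(benzyloxy)ethyl]-2-methylidene-4-(TBSOCH2)cyclohexyl]-2-methylpropanedioate
Product: 16 2-[(1S,3R,4S)-3-[2-(benzyloxy)ethyl]-2-methylidene-4-(TBSOCH2)cyclohexyl]-2-methylpropane-1,3-diol
Conditions: LiAlH4, THF, 0 °C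
Reagents that add atoms: none
Why: Hydride reduction of the 2,2-disubstituted malonate to the prochiral 1,3-diol, the silyl ether, benzyl ether and alkene being inert.

Step 12
Reactants: 16 2-[(1S,3R,4S)-3-[2-(benzyloxy)ethyl]-2-methylidene-4-(TBSOCH2)cyclohexyl]-2-methylpropane-1,3-diol
Product: 17 2-[(1S,3R,4S)-3-[2-(benzyloxy)ethyl]-2-methylidene-4-(TBSOCH2)cyclohexyl]-2-methylpropanedial
Conditions: Dess–Martin periodinane, CH2Cl2, 0 °C to rt; used crude
Reagents that add atoms: none
Why: Dess–Martin oxidation of both neopentyl hydroxyls gives the non-enolisable 2,2-disubstituted malondialdehyde, which cannot epimerise.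

Step 13
Reactants: 17 2-[(1S,3R,4S)-3-[2-(benzyloxy)ethyl]-2-methylidene-4-(TBSOCH2)cyclohexyl]-2-methylpropanedial; 18 acrolein
Product: 20 (1S,2R,3S,4aS,5R,6S,8aS)-5-[2-(benzyloxy)ethyl]-2-hydroxy-1,4a-dimethyl-6-(TBSOCH2)decahydronaphthalene-1,3-dicarbaldehyde, via ring-open iron enolate 19 (not isolated)
Conditions: Fe(acac)3 (30 mol %), PhSiH2(OiPr) (2 equiv), 18 (3 equiv), EtOH/THF, 0 °C to rt
Reagents that add atoms: none
Why: An iron hydride formed from Fe(acac)3 and the silane passes a hydrogen atom to the methylene carbon C20, the tertiary C10 radical adds to the β-carbon of acrolein (C1–C10 bond), the α-formyl radical is reduced by iron to an enolate (radical–polar crossover), and this enolate attacks one formyl group of the malondialdehyde (C2–C3 bond). The closest known reaction type is the iron-catalysed, hydrogen-atom-transfer-initiated Giese–aldol annulation of an alkene-tethered aldehyde with an α,β-unsaturated carbonyl compound. Ring A closes by a 6-(enolexo)-exo-trig aldol addition after an intermolecular Giese addition, giving the trans-decalin. C10 is controlled by its two equatorial neighbours on C5 and C9, which should steer acrolein to the equatorial side anti to both and leave the new methyl axial and trans to H-5, as in conjugate additions of other 1-methylcyclohexyl radicals flanked by two equatorial substituents. C4 is controlled in the chair aldol transition state by that axial methyl, which should tolerate the flat formyl group but not the C4 methyl in the 1,3-diaxial position, so the unreacted arm ends axial as the future C19; C3 should follow from an iron-bridged, equatorial orientation of the reacting carbonyl syn to the spectator formyl group (equatorial hydroxyl), and the epimerisable C2 formyl group should settle equatorial before its removal in step 14. The step needs hydrogen-atom transfer at one alkene only, Giese addition ahead of reduction of the radical, and a choice between two formyl groups; these are secured by the methylene being the only alkene in 17, by excess acrolein, and by the C10 methyl.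

Step 14
Reactants: 20 (1S,2R,3S,4aS,5R,6S,8aS)-5-[2-(benzyloxy)ethyl]-2-hydroxy-1,4a-dimethyl-6-(TBSOCH2)decahydronaphthalene-1,3-dicarbaldehyde
Product: 21 (1S,2R,4aS,5R,6S,8aS)-5-[2-(benzyloxy)ethyl]-2-hydroxy-1,4a-dimethyl-6-(TBSOCH2)decahydronaphthalene-1-carbaldehyde
Conditions: RhCl(PPh3)3 (1.1 equiv), toluene, 90 °C
Reagents that add atoms: none
Why: Tsuji–Wilkinson decarbonylation, in which oxidative addition into the formyl C–H bond is sterically demanding, so the secondary C2 formyl group should react in preference to the neopentyl, axial formyl group on C4, and C–H reductive elimination removes the activating group and the C2 stereocentre.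

Step 15
Reactants: 21 (1S,2R,4aS,5R,6S,8aS)-5-[2-(benzyloxy)ethyl]-2-hydroxy-1,4a-dimethyl-6-(TBSOCH2)decahydronaphthalene-1-carbaldehyde
Product: 22 (1R,2R,4aS,5R,6S,8aS)-5-[2-(benzyloxy)ethyl]-1-(hydroxymethyl)-1,4a-dimethyl-6-(TBSOCH2)decahydronaphthalen-2-ol
Conditions: NaBH4, MeOH, 0 °C
Reagents that add atoms: none
Why: Borohydride reduction of the remaining aldehyde gives the C19 hydroxymethyl group without affecting any stereocentre.

Step 16
Reactants: 22 (1R,2R,4aS,5R,6S,8aS)-5-[2-(benzyloxy)ethyl]-1-(hydroxymethyl)-1,4a-dimethyl-6-(TBSOCH2)decahydronaphthalen-2-ol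
Product: 23 3,19-O-isopropylidene acetal of 22
Conditions: Me2C(OMe)2, PPTS (cat.), CH2Cl2, rt
Reagents that add atoms: 2,2-dimethoxypropane, COC(C)(C)OC
Why: Acid-catalysed transacetalisation joins the equatorial C3 hydroxyl and the axial C19 hydroxymethyl group in a six-membered isopropylidene acetal, masking both for the organometallic step.

Step 17
Reactants: 23 3,19-O-isopropylidene acetal of 22
Product: 24 C12 primary alcohol (debenzylated 23)
Conditions: H2 (1 atm), Pd/C, EtOAc, rt
Reagents that add atoms: none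
Why: Hydrogenolysis of the benzyl ether, with no alkene present and the acetal and silyl ether stable.

Step 18
Reactants: 24 C12 primary alcohol (debenzylated 23)
Product: 25 C12 primary iodide
Conditions: I2, PPh3, imidazole, THF, 0 °C
Reagents that add atoms: iodine, II
Why: Appel-type iodination of the unhindered primary alcohol by SN2 displacement of the alkoxyphosphonium ion.

Step 19
Reactants: 25 C12 primary iodide; 26 3-bromofuran-2(5H)-one
Product: 28 3,19-O-isopropylidene-17-O-TBS derivative of the target, via alkylzinc iodide 27 (not isolated)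
Conditions: Zn dust, LiCl, THF, 40 °C; then 26, Pd(OAc)2 (2 mol %), SPhos (4 mol %), THF, rt
Reagents that add atoms: none
Why: Zinc insertion into the primary iodide followed by Pd-catalysed Negishi sp3–sp2 coupling with the α-bromobutenolide forms C12–C13 and brings in the intact 2(5H)-furanone without creating a stereocentre.

Step 20
Reactants: 28 3,19-O-isopropylidene-17-O-TBS derivative of the target
Product: 29 14-deoxy-17-hydroxyandrographolide
Conditions: 1 M aq. HCl, THF, rt
Reagents that add atoms: none
Why: Aqueous acid hydrolyses the isopropylidene acetal and the primary silyl ether in one operation, the butenolide being acid-stable and no stereocentre being touched.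

**Compound list**
1 | (S)-cyclohex-3-ene-1-carboxylic acid | OC(=O)[C@@H]1CC=CCC1 | starting material
2 | (1S,4S,5S)-4-iodo-6-oxabicyclo[3.2.1]octan-7-one | O=C1O[C@H]2C[C@@H]1CC[C@@H]2I | intermediate
3 | (1S,5S)-6-oxabicyclo[3.2.1]oct-3-en-7-one | O=C1O[C@H]2C[C@@H]1CC=C2 | intermediate
4 | (1S,5S)-5-(hydroxymethyl)cyclohex-2-en-1-ol (cis) | O[C@@H]1C=CC[C@H](CO)C1 | intermediate
5 | (1S,5S)-5-(TBSOCH2)cyclohex-2-en-1-ol | O[C@@H]1C=CC[C@H](CO[Si](C)(C)C(C)(C)C)C1 | intermediate
6 | (S)-5-(TBSOCH2)cyclohex-2-en-1-one | O=C1C=CC[C@H](CO[Si](C)(C)C(C)(C)C)C1 | intermediate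
7 | 2-(benzyloxy)ethanol | OCCOCc1ccccc1 | starting material
8 | 2-(benzyloxy)ethyl trifluoromethanesulfonate | O=S(=O)(OCCOCc1ccccc1)C(F)(F)F | intermediate
9 | lithium dienolate of 6 (O–C10=C9, C5=C6 kept; not isolated) | [Li]OC1=C[C@@H](CO[Si](C)(C)C(C)(C)C)CC=C1 | intermediate
10 | (5S,6R)-6-[2-(benzyloxy)ethyl]-5-(TBSOCH2)cyclohex-2-en-1-one | O=C1C=CC[C@H](CO[Si](C)(C)C(C)(C)C)[C@H]1CCOCc1ccccc1 | intermediate
11 | {(1S,2R)-2-[2-(benzyloxy)ethyl]-3-(triethylsilyloxy)cyclohex-3-en-1-yl}methyl TBS ether | CC[Si](CC)(CC)OC1=CCC[C@H](CO[Si](C)(C)C(C)(C)C)[C@H]1CCOCc1ccccc1 | intermediate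
12 | diethyl 2-bromo-2-methylpropanedioate | CCOC(=O)C(C)(Br)C(=O)OCC | starting material
13 | diethyl 2-[(1RS,3R,4S)-3-[2-(benzyloxy)ethyl]-2-oxo-4-(TBSOCH2)cyclohexyl]-2-methylpropanedioate (C5-epimer mixture; not isolated) | CCOC(=O)C(C)(C(=O)OCC)C1CC[C@H](CO[Si](C)(C)C(C)(C)C)[C@@H](CCOCc2ccccc2)C1=O | intermediate
14 | diethyl 2-[(1R,3R,4S)-3-[2-(benzyloxy)ethyl]-2-oxo-4-(TBSOCH2)cyclohexyl]-2-methylpropanedioate (all ring substituents equatorial) | CCOC(=O)C(C)(C(=O)OCC)[C@H]1CC[C@H](CO[Si](C)(C)C(C)(C)C)[C@@H](CCOCc2ccccc2)C1=O | intermediate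
15 | diethyl 2-[(1S,3R,4S)-3-[2-(benzyloxy)ethyl]-2-methylidene-4-(TBSOCH2)cyclohexyl]-2-methylpropanedioate | CCOC(=O)C(C)(C(=O)OCC)[C@H]1CC[C@H](CO[Si](C)(C)C(C)(C)C)[C@@H](CCOCc2ccccc2)C1=C | intermediate
16 | 2-[(1S,3R,4S)-3-[2-(benzyloxy)ethyl]-2-methylidene-4-(TBSOCH2)cyclohexyl]-2-methylpropane-1,3-diol | OCC(C)(CO)[C@H]1CC[C@H](CO[Si](C)(C)C(C)(C)C)[C@@H](CCOCc2ccccc2)C1=C | intermediate
17 | 2-[(1S,3R,4S)-3-[2-(benzyloxy)ethyl]-2-methylidene-4-(TBSOCH2)cyclohexyl]-2-methylpropanedial | O=CC(C)(C=O)[C@H]1CC[C@H](CO[Si](C)(C)C(C)(C)C)[C@@H](CCOCc2ccccc2)C1=C | intermediate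
18 | acrolein (prop-2-enal) | C=CC=O | starting material
19 | ring-open iron enolate after the Giese addition (drawn as the free enol; not isolated) | O=CC(C)(C=O)[C@H]1CC[C@H](CO[Si](C)(C)C(C)(C)C)[C@@H](CCOCc2ccccc2)[C@]1(C)CC=CO | intermediate
20 | (1S,2R,3S,4aS,5R,6S,8aS)-5-[2-(benzyloxy)ethyl]-2-hydroxy-1,4a-dimethyl-6-(TBSOCH2)decahydronaphthalene-1,3-dicarbaldehyde (trans-decalin; C10 methyl and C4 formyl axial and syn; 3-OH and 2-CHO equatorial) | C[C@]1(C=O)[C@H]2CC[C@H](CO[Si](C)(C)C(C)(C)C)[C@@H](CCOCc3ccccc3)[C@]2(C)C[C@H](C=O)[C@H]1O | intermediate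
21 | (1S,2R,4aS,5R,6S,8aS)-5-[2-(benzyloxy)ethyl]-2-hydroxy-1,4a-dimethyl-6-(TBSOCH2)decahydronaphthalene-1-carbaldehyde | C[C@]1(C=O)[C@H]2CC[C@H](CO[Si](C)(C)C(C)(C)C)[C@@H](CCOCc3ccccc3)[C@]2(C)CC[C@H]1O | intermediate
22 | (1R,2R,4aS,5R,6S,8aS)-5-[2-(benzyloxy)ethyl]-1-(hydroxymethyl)-1,4a-dimethyl-6-(TBSOCH2)decahydronaphthalen-2-ol | C[C@]1(CO)[C@H]2CC[C@H](CO[Si](C)(C)C(C)(C)C)[C@@H](CCOCc3ccccc3)[C@]2(C)CC[C@H]1O | intermediate
23 | 3,19-O-isopropylidene acetal of 22 (1,3-dioxane across C3–O and C19–O) | C[C@]1(COC3(C)C)[C@H]2CC[C@H](CO[Si](C)(C)C(C)(C)C)[C@@H](CCOCc4ccccc4)[C@]2(C)CC[C@H]1O3 | intermediate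
24 | C12 primary alcohol (debenzylated 23) | C[C@]1(COC3(C)C)[C@H]2CC[C@H](CO[Si](C)(C)C(C)(C)C)[C@@H](CCO)[C@]2(C)CC[C@H]1O3 | intermediate
25 | C12 primary iodide | C[C@]1(COC3(C)C)[C@H]2CC[C@H](CO[Si](C)(C)C(C)(C)C)[C@@H](CCI)[C@]2(C)CC[C@H]1O3 | intermediate
26 | 3-bromofuran-2(5H)-one | O=C1OCC=C1Br | starting material
27 | alkylzinc iodide from 25 (not isolated) | C[C@]1(COC3(C)C)[C@H]2CC[C@H](CO[Si](C)(C)C(C)(C)C)[C@@H](CC[Zn]I)[C@]2(C)CC[C@H]1O3 | intermediate
28 | 3,19-O-isopropylidene-17-O-TBS derivative of the target | C[C@]1(COC3(C)C)[C@H]2CC[C@H](CO[Si](C)(C)C(C)(C)C)[C@@H](CCC4=CCOC4=O)[C@]2(C)CC[C@H]1O3 | intermediate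
29 | 14-deoxy-17-hydroxyandrographolide | C[C@]1(CO)[C@H]2CC[C@H](CO)[C@@H](CCC3=CCOC3=O)[C@]2(C)CC[C@H]1O | target

Total step count: 20. Longest linear sequence: 19 steps (steps 1–5 and 7–20; step 6 prepares the alkylating agent).

**Steps most likely to fail**

Step 13. The C10 radical may be reduced before it adds to acrolein, or the enolate may be protonated before it closes. The choice between the two formyl groups or between the two faces of the radical may be incomplete, and the aldolate may reopen by retro-aldol cleavage. The fallback separates the two bond formations. It sets out from 17 and 18: a reductive olefin coupling under fully protic conditions (Fe(acac)3, PhSiH3, EtOH/ethylene glycol) is stopped at the ring-open trialdehyde F1. F1 is then closed by a reversible amine-catalysed 6-enolexo aldolisation (proline, DMSO, rt), in which the chair with the axial formyl group and the equatorial hydroxyl should be the most stable. The route is rejoined at 20.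

Step 14. The hindered C4 formyl group may also be lost, or the β-hydroxy aldehyde may dehydrate or reopen at the temperature needed. The fallback differentiates the two arms of C4 before ring A is made, so that only one formyl group is present. It sets out from 16: a lipase-catalysed desymmetrising acetylation (vinyl acetate, lipase screened for the arm that becomes C19) should give the mono-acetate F2. Dess–Martin oxidation gives the aldehyde acetate F3, and the same iron-catalysed annulation with 18 gives the annulated hydroxy aldehyde acetate F4. RhCl(PPh3)3 then has a single formyl group to remove and gives the hydroxy acetate F5. K2CO3 in MeOH cleaves the acetate and the route is rejoined at 22.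

Step 19. The alkylzinc may be protonated or may form slowly, and the bromobutenolide may decompose or couple sluggishly. The fallback builds the unsaturation after the C–C bond. It sets out from 25: alkylation of the lithium enolate of commercial 3-(phenylsulfanyl)oxolan-2-one (LiN(iPr)2, THF/DMPU) gives the α-phenylsulfanyl lactone F6 as a mixture of C13 epimers. mCPBA at −78 °C gives the sulfoxide F7, and thermal syn-elimination toward the ring (toluene, 110 °C, CaCO3) should give the endocyclic butenolide. The route is rejoined at 28.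

Further compounds
F1 | step 13 | ring-open trialdehyde, 2-methyl-2-[2-methyl-2-(3-oxopropyl)cyclohexyl]propanedial carrying the C8 and C9 substituents of 17 | O=CC(C)(C=O)[C@H]1CC[C@H](CO[Si](C)(C)C(C)(C)C)[C@@H](CCOCc2ccccc2)[C@]1(C)CCC=O
F2 | step 14 | mono-acetate of 16 (arm that becomes C19 acetylated) | C[C@](CO)(COC(C)=O)[C@H]1CC[C@H](CO[Si](C)(C)C(C)(C)C)[C@@H](CCOCc2ccccc2)C1=C
F3 | step 14 | aldehyde acetate from F2 | C[C@](C=O)(COC(C)=O)[C@H]1CC[C@H](CO[Si](C)(C)C(C)(C)C)[C@@H](CCOCc2ccccc2)C1=C
F4 | step 14 | annulated hydroxy aldehyde acetate (C2 formyl, C3 hydroxyl, C19 acetate) | C[C@]1(COC(C)=O)[C@H]2CC[C@H](CO[Si](C)(C)C(C)(C)C)[C@@H](CCOCc3ccccc3)[C@]2(C)C[C@H](C=O)[C@H]1O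
F5 | step 14 | hydroxy acetate after decarbonylation (19-O-acetate of 22) | C[C@]1(COC(C)=O)[C@H]2CC[C@H](CO[Si](C)(C)C(C)(C)C)[C@@H](CCOCc3ccccc3)[C@]2(C)CC[C@H]1O
F6 | step 19 | α-phenylsulfanyl lactone (C13 epimers) | C[C@]1(COC3(C)C)[C@H]2CC[C@H](CO[Si](C)(C)C(C)(C)C)[C@@H](CCC4(Sc5ccccc5)CCOC4=O)[C@]2(C)CC[C@H]1O3
F7 | step 19 | sulfoxide of F6 | C[C@]1(COC3(C)C)[C@H]2CC[C@H](CO[Si](C)(C)C(C)(C)C)[C@@H](CCC4(S(=O)c5ccccc5)CCOC4=O)[C@]2(C)CC[C@H]1O3
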